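## The problem

The target 24 is a 3,3a,4,5-tetrahydro-1-benzofuran-6(2H)-one. An oxolane (ring A: O1, C2, C3, C3a, C7a) shares the C3a–C7a bond with a cyclohexenone (ring B: C3a, C4, C5, C6, C7, C7a), and O1–C7a=C7–C6=O is a vinylogous ester. Three contiguous stereocentres sit on ring A: C2 (methyl), C3 (3,4,5-trimethoxyphenyl) and the quaternary C3a (allyl), with methyl and aryl trans and aryl and allyl cis. A fourth, C5 (methoxy), lies across ring B, trans to the allyl group. If C2, C3 and C3a are made together in an open chain, one purchased or auxiliary-made centre (C2) can set the other two. C3a can then set C5, because the allyl group is pseudo-axial on ring B, shields one face of a C5 enolate and leaves the trans methoxy group equatorial. The groups that limit the chemistry are the vinylogous ester (acid, hydride, hard nucleophiles), the epimerisable α-methoxy ketone at C5, the terminal alkene (no hydrogenation, peracid or α-keto radical chemistry) and the electron-rich arene. The enabling feature is that the aryl group sits on C3 and the ring oxygen on the methyl-bearing C2. Oxygen capture of a benzylic cation would give the opposite arrangement, so the C3–aryl and O1–C2 bonds are best traced to an aryl group that began on C2 and moved to C3 across a bridged ion. O1 is at the same time the carbonyl oxygen of a ring B vinylogous ester, five atoms from C2.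

## Retrosynthesis

**C5 methoxy (24 to 21).** The C5–O bond and its O-methyl group are removed first, through hydroxy ketone 23 to ketone 21. C5 is the only enolisable position of 21, since C3a is quaternary and C7 is part of the enol ether, so no regiochemical question arises. Removing the C5 group also removes the most base-sensitive function from all earlier steps. The forward reaction must deliver oxygen trans to the allyl group, which is both the kinetically open face and the more stable arrangement.

**Ring A (21 to 18).** The O1–C2 and C3–aryl bonds are cut and the aryl group is returned to C2, which opens ring A and leads to mesylate 18. The neighbouring cuts are less attractive. Cutting O1–C7a alone needs an open chain that already has aryl on C3 and oxygen on C2. Cutting C3–C3a alone needs alkylation of a hindered enolate by a secondary electrophile. In 18 the side chain is an aldol of a simple 2-arylpropanal, and ring B still carries both of its oxygens as a dimethoxy enone. The forward step must invert C3 and C2 stereospecifically and the C7a carbonyl oxygen must capture the bridged ion at C2. Applying the two inversions backwards to 21 gives the (1S,2R) side chain on (R)-configured C3a drawn for 18.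

**C3a–C3 bond (18 to 7 and 15).** Mesylate 18 comes from alcohol 17, and the C3a–C3 bond of 17 is an aldol bond between the enolate of allyl enone 7 and aldehyde 15. The cut divides the molecule into two fragments of similar size and makes the leaving-group oxygen as the bond forms. Running the aldol after the allylation keeps a retro-aldol-prone β-hydroxy ketone away from a second enolate alkylation. It also means that 7 can be racemic, because its only stereocentre becomes trigonal in the enolate. The forward reaction must combine a closed chair transition state (aldehyde residue equatorial) with Felkin–Anh addition. This combination gives exactly the configuration of 17.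

**Ring B fragment (7 to 1).** The C3a–allyl bond is cut to 2,3-dimethoxycyclohex-2-en-1-one 4 and allyl bromide 5 (kinetic α'-alkylation). Enone 4 is the methyl enol ether of 2-methoxy-1,3-dione 3. The C7–O bond of 3 is cut to diazo dione 2 and methanol (carbenoid O–H insertion), and 2 comes from cyclohexane-1,3-dione 1 by diazo transfer. All six ring B carbons are bought in one piece, and each step is a standard operation on a symmetric intermediate.

**Aldehyde fragment (15 to 8).** Aldehyde 15 is taken back through alcohol 14 to imide 13. The C–CH3 bond of 13 is cut to imide 11, which is made from 3,4,5-trimethoxyphenylacetic acid 8 and oxazolidinone 9. Auxiliary-controlled methylation is preferred to a catalytic route because it gives the benzylic centre in reliably high purity. The α-aryl aldehyde is made only in the last step of the fragment and is used at once.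

## Roads not taken

**Alternative 1: Michael–Claisen annulation of ring B onto a lactone.**
- Cut: the C3a–C4 and C7–C7a bonds. Ring A is kept as the butyrolactone A1 ((4R,5R)-5-methyl-3-(prop-2-en-1-yl)-4-(3,4,5-trimethoxyphenyl)oxolan-2-one). Ring B carbons C4 to C7 come from the enone A2 (1,3-dimethoxybut-3-en-2-one).
- Forward key step: the enolate of A1 adds to A2 on the face away from the C3 aryl group. The ketone enolate, after shifting to the methoxymethyl side, acylates the lactone carbonyl and opens it to the dione enol A3. Cyclodehydration of A3 would give 24 directly.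
- Merits: A1 should be available in a few steps by conjugate arylation of an unsaturated lactone and allylation. C3a is set by a substituent on the adjacent ring carbon, which is more secure than the open-chain aldol of step 9. The C5 methoxy group arrives with A2, so no late oxidation is needed. On paper the route is several steps shorter than the chosen one.
- Weak points: A2 is an α-alkoxy enone, a deactivated acceptor that polymerises easily. A fully substituted lactone enolate must form the quaternary carbon in a reversible Michael addition. The enolate formed first lies at C5 and must move to C7 before it can attack a carbonyl flanked by the new quaternary carbon. Retro-Michael, O-acylation and retro-Claisen cleavage of A3 all compete.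
- Comparison: this road is better in step count and in control of C3a. The chosen plan sets against it that no carbon–carbon bond has to be made to a hindered carbonyl, that ring B is bought intact, and that its risky step is an intramolecular, stereospecific ionisation. Alternative 1 instead relies on a bimolecular tandem reaction with an unfavourable equilibrium.

**Alternative 2: squarate ring expansion.**
- Cut: the C3a–C7a bond. Ring B grows from dimethyl squarate A4 by way of the 4-alkenyl-4-hydroxycyclobutenone A5.
- Forward key step: heating A5 opens the four-membered ring to a dienylketene. The ketene carbon closes onto the disubstituted alkene terminus and, after tautomerisation, gives the enedione A6.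
- Merits: both methoxy-bearing carbons of ring B come from A4, and the quaternary carbon forms in a pericyclic step without base.
- Weak points: A6 has its carbonyls at C5 and C7a and its enol ethers at C6 and C7, one position away from the target pattern. The C5 carbonyl must be reduced and methylated, the C6 enol ether hydrolysed selectively, the silyl ether removed and ring A closed. The alkenyl-lithium partner needs a stereodefined trisubstituted vinyl halide that already carries aryl on C3 and oxygen on C2, so the regiochemical problem is only moved upstream. The configuration of C3a depends on the face of the alkene that the ketene approaches, controlled only by the neighbouring C3 centre. Closure onto a fully substituted terminus is slow.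
- Comparison: this road is longer and less well controlled. Its one advantage is that it avoids the diazo chemistry of steps 1 and 2, against which the chosen plan sets three routine steps to 4.

**Alternative 3: carbene-catalysed acyloin closure.**
- Cut: the C5–C6 bond. Ring B is closed last from the dialdehyde A7.
- Forward key step: an N-heterocyclic carbene converts the C5 aldehyde into an acyl anion equivalent that adds to the C6 aldehyde. Ketol transposition then gives the conjugated C6 ketone with the C5 hydroxyl, A8, which is the same compound as 23.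
- Merits: the C5 oxygen is installed under mild, catalytic conditions without strong base or oxidant, and C5 is set under thermodynamic control. In this respect the road is at least as good as step 12.
- Weak points: A7 already contains ring A with all three contiguous stereocentres, so the key step solves none of the hard problems. The C6 aldehyde is a push–pull enal and a poor electrophile, and the enolisable C5 aldehyde can undergo aldol or self-benzoin reactions. Two differentiated aldehydes must be carried through a ring A synthesis.
- Comparison: the chosen plan reaches the same compound, 23, by a single enolate oxidation of 21, which is far shorter.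

Key step: step 11

Remark: 3 is drawn as its enol; 7 is used as the racemate because its stereocentre becomes the trigonal carbon of enolate 16; the change of the C3a descriptor from R (17, 18, 21) to S (23, 24) is a priority change, not an inversion.

## Route

Step 1
Reactants: 1 cyclohexane-1,3-dione
Product: 2 2-diazocyclohexane-1,3-dione
Conditions: 4-acetamidobenzenesulfonyl azide, Et3N, MeCN, 0 °C to rt
Reagents that add atoms: 4-acetamidobenzenesulfonyl azide, CC(=O)Nc1ccc(cc1)S(=O)(=O)N=[N+]=[N-]
Why: Regitz diazo transfer to the acidic methylene of a 1,3-dione is routine; the sulfonamide by-product is removed by filtration and base wash.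

Step 2
Reactants: 2 2-diazocyclohexane-1,3-dione
Product: 3 2-methoxycyclohexane-1,3-dione (enol form 3-hydroxy-2-methoxycyclohex-2-en-1-one)
Conditions: Rh2(OAc)4 (1 mol%), MeOH/CH2Cl2, 40 °C
Reagents that add atoms: methanol, CO
Why: The carbenoid formed from a 2-diazo-1,3-dione and Rh2(OAc)4 inserts into the O–H bond of methanol (carbenoid O–H insertion), which places the future C7 methoxy group; the product enolises.

Step 3
Reactants: 3 2-methoxycyclohexane-1,3-dione
Product: 4 2,3-dimethoxycyclohex-2-en-1-one
Conditions: HC(OMe)3, MeOH, TsOH·H2O (cat.), rt to 50 °C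
Reagents that add atoms: methanol, CO; trimethyl orthoformate, COC(OC)OC
Why: Acid-catalysed enol etherification of a 1,3-dione (vinylogous ester formation); the dione is symmetric, so one product is possible, and the orthoformate consumes the water.

Step 4
Reactants: 4 2,3-dimethoxycyclohex-2-en-1-one; 5 allyl bromide
Product: 7 rac-2,3-dimethoxy-6-(prop-2-en-1-yl)cyclohex-2-en-1-one, via lithium dienolate 6 (not isolated)
Conditions: LiN(i-Pr)2, THF, −78 °C; then 5, −78 to 0 °C
Reagents that add atoms: none
Why: Kinetic α'-deprotonation of a vinylogous ester and C-alkylation of the cross-conjugated dienolate (Stork–Danheiser alkylation); the new centre is racemic and is erased in step 9.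

Step 5
Reactants: 8 2-(3,4,5-trimethoxyphenyl)acetic acid; 9 (4R)-4-benzyl-1,3-oxazolidin-2-one
Product: 11 (4R)-4-benzyl-3-[2-(3,4,5-trimethoxyphenyl)acetyl]-1,3-oxazolidin-2-one, via mixed pivalic anhydride 10 (not isolated)
Conditions: t-BuCOCl, Et3N, THF, −20 °C; then 9, LiCl, −20 °C to rt
Reagents that add atoms: none
Why: N-Acylation of the oxazolidinone through the mixed anhydride with LiCl/Et3N activation is a standard entry to N-acyl oxazolidinones and needs no strong base.

Step 6
Reactants: 11 (4R)-4-benzyl-3-[2-(3,4,5-trimethoxyphenyl)acetyl]-1,3-oxazolidin-2-one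
Product: 13 (4R)-4-benzyl-3-[(2R)-2-(3,4,5-trimethoxyphenyl)propanoyl]-1,3-oxazolidin-2-one, via sodium Z-enolate 12 (not isolated)
Conditions: NaN(SiMe3)2, THF, −78 °C; MeI, −78 °C
Reagents that add atoms: iodomethane, CI
Why: Evans alkylation: the chelated Z-enolate 12 is methylated on the face away from the benzyl group, which with the (R)-auxiliary sets the (R) benzylic centre.

Step 7
Reactants: 13 (4R)-4-benzyl-3-[(2R)-2-(3,4,5-trimethoxyphenyl)propanoyl]-1,3-oxazolidin-2-one
Product: 14 (2R)-2-(3,4,5-trimethoxyphenyl)propan-1-ol
Conditions: LiBH4, MeOH (1 equiv), THF, 0 °C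
Reagents that add atoms: none
Why: Reductive cleavage of the imide with LiBH4 gives the primary alcohol without enolising the benzylic centre and returns the auxiliary 9.

Step 8
Reactants: 14 (2R)-2-(3,4,5-trimethoxyphenyl)propan-1-ol
Product: 15 (2R)-2-(3,4,5-trimethoxyphenyl)propanal
Conditions: Dess–Martin periodinane, CH2Cl2, 0 °C to rt; filtered and used at once
Reagents that add atoms: none
Why: Dess–Martin oxidation is base-free, so the configurationally labile α-aryl aldehyde should form without racemisation if it is used without storage or chromatography.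

Step 9
Reactants: 7 rac-2,3-dimethoxy-6-(prop-2-en-1-yl)cyclohex-2-en-1-one; 15 (2R)-2-(3,4,5-trimethoxyphenyl)propanal
Product: 17 (6R)-6-[(1S,2R)-1-hydroxy-2-(3,4,5-trimethoxyphenyl)propyl]-2,3-dimethoxy-6-(prop-2-en-1-yl)cyclohex-2-en-1-one, via lithium dienolate 16 (not isolated)
Conditions: LiN(i-Pr)2, THF, −78 °C; then 15, −78 °C, short contact; AcOH quench at −78 °C
Reagents that add atoms: none
Why: Directed aldol addition of a tetrasubstituted enolate: the closed Zimmerman–Traxler chair with the aldehyde residue equatorial and the allyl group pseudo-axial sets C3a relative to C3, and Felkin–Anh attack anti to the aryl group sets C3 relative to the benzylic centre. The cold acidic quench guards against retro-aldol cleavage and aldehyde enolisation.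

Step 10
Reactants: 17 (6R)-6-[(1S,2R)-1-hydroxy-2-(3,4,5-trimethoxyphenyl)propyl]-2,3-dimethoxy-6-(prop-2-en-1-yl)cyclohex-2-en-1-one
Product: 18 (1S,2R)-1-[(1R)-3,4-dimethoxy-2-oxo-1-(prop-2-en-1-yl)cyclohex-3-en-1-yl]-2-(3,4,5-trimethoxyphenyl)propyl methanesulfonate
Conditions: MsCl, Et3N, CH2Cl2, −20 to 0 °C; short silica plug, used directly
Reagents that add atoms: methanesulfonyl chloride, CS(=O)(=O)Cl
Why: Sulfonylation through sulfene reaches hindered secondary alcohols; the neighbouring quaternary carbon has no hydrogen, so β-elimination to an enone cannot occur, and the configuration at the carbinol carbon is retained.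

Step 11
Reactants: 18 (1S,2R)-1-[(1R)-3,4-dimethoxy-2-oxo-1-(prop-2-en-1-yl)cyclohex-3-en-1-yl]-2-(3,4,5-trimethoxyphenyl)propyl methanesulfonate
Product: 21 (2R,3S,3aR)-7-methoxy-2-methyl-3a-(prop-2-en-1-yl)-3-(3,4,5-trimethoxyphenyl)-3,3a,4,5-tetrahydro-1-benzofuran-6(2H)-one, via phenonium mesylate 19 (not isolated), via methoxy-oxocarbenium mesylate 20 (not isolated)
Conditions: (CF3)2CHOH (HFIP), NaHCO3 (solid), 0 to 40 °C; concentrate
Reagents that add atoms: none
Why: In the strongly ionising, weakly nucleophilic solvent the C3–O bond breaks with rear-side participation of the aryl group on C2, so that the bridged phenonium ion 19 forms instead of an open cation beside the quaternary carbon. The C7a carbonyl oxygen of the vinylogous ester then opens the three-membered ring at C2 in a 5-exo-tet closure of ring A and gives the methoxy-oxocarbenium ion 20. Its O-methyl group is taken by the mesylate counter-ion in an SN2 step, at the latest on concentration, which frees the C6 ketone and leaves the C7=C7a enol ether. The closest known reaction type is solvolytic 1,2-aryl migration through a phenonium ion with capture by an internal oxygen nucleophile, joined to the dealkylative O-cyclisation known from halo-etherification of 3-alkoxy enones. C3 is set by inversion because the aryl group enters anti to the leaving group, and C2 is set by inversion because oxygen enters anti to the departing aryl bridge; both follow from the centres fixed in step 9, and C3a is untouched. The step needs ring opening at C2 and not C3, which is secured because attack at C3 would form an oxetane. It also needs aryl bridging to outrun shift of a C3a substituent or proton loss, which the electron-rich ring, the antiperiplanar rotamer and the solvent favour. A mesylate is chosen over a triflate because its anion is nucleophilic enough to remove the methyl group, and the bicarbonate only buffers adventitious acid.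

Step 12
Reactants: 21 (2R,3S,3aR)-7-methoxy-2-methyl-3a-(prop-2-en-1-yl)-3-(3,4,5-trimethoxyphenyl)-3,3a,4,5-tetrahydro-1-benzofuran-6(2H)-one
Product: 23 (2R,3S,3aS,5S)-5-hydroxy-7-methoxy-2-methyl-3a-(prop-2-en-1-yl)-3-(3,4,5-trimethoxyphenyl)-3,3a,4,5-tetrahydro-1-benzofuran-6(2H)-one, via potassium enolate 22 (not isolated)
Conditions: KN(SiMe3)2, THF, −78 °C; 3-phenyl-2-(phenylsulfonyl)oxaziridine, −78 °C; AcOH quench
Reagents that add atoms: 3-phenyl-2-(phenylsulfonyl)oxaziridine, O=S(=O)(c1ccccc1)N1OC1c1ccccc1
Why: Only C5 can be deprotonated, and the oxaziridine transfers oxygen to the enolate (Davis oxidation) on the face away from the pseudo-axial allyl group; the resulting hydroxyl is trans to allyl and equatorial, so kinetic and thermodynamic preferences agree.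

Step 13
Reactants: 23 (2R,3S,3aS,5S)-5-hydroxy-7-methoxy-2-methyl-3a-(prop-2-en-1-yl)-3-(3,4,5-trimethoxyphenyl)-3,3a,4,5-tetrahydro-1-benzofuran-6(2H)-one
Product: 24 (2R,3S,3aS,5S)-5,7-dimethoxy-2-methyl-3a-(prop-2-en-1-yl)-3-(3,4,5-trimethoxyphenyl)-3,3a,4,5-tetrahydro-1-benzofuran-6(2H)-one
Conditions: MeI, Ag2O, 4 Å molecular sieves, CH2Cl2, rt, dark
Reagents that add atoms: iodomethane, CI
Why: Purdie methylation etherifies the α-hydroxy ketone without a strong base, so C5 should not epimerise and the nucleophilic vinylogous ester carbonyl is not alkylated as it could be by oxonium or triflate reagents.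

## Compound list

1 | cyclohexane-1,3-dione | O=C1CCCC(=O)C1 | starting material
2 | 2-diazocyclohexane-1,3-dione | [N-]=[N+]=C1C(=O)CCCC1=O | intermediate
3 | 2-methoxycyclohexane-1,3-dione (enol form 3-hydroxy-2-methoxycyclohex-2-en-1-one) | COC1=C(O)CCCC1=O | intermediate
4 | 2,3-dimethoxycyclohex-2-en-1-one | COC1=C(OC)C(=O)CCC1 | intermediate
5 | allyl bromide (3-bromoprop-1-ene) | C=CCBr | starting material
6 | lithium 5,6-dimethoxycyclohexa-1,5-dien-1-olate | [Li]OC1=CCCC(OC)=C1OC | intermediate (not isolated)
7 | rac-2,3-dimethoxy-6-(prop-2-en-1-yl)cyclohex-2-en-1-one | C=CCC1CCC(OC)=C(OC)C1=O | intermediate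
8 | 2-(3,4,5-trimethoxyphenyl)acetic acid | OC(=O)Cc1cc(OC)c(OC)c(OC)c1 | starting material
9 | (4R)-4-benzyl-1,3-oxazolidin-2-one | O=C1N[C@H](Cc2ccccc2)CO1 | starting material
10 | 2,2-dimethylpropanoic 2-(3,4,5-trimethoxyphenyl)acetic anhydride | CC(C)(C)C(=O)OC(=O)Cc1cc(OC)c(OC)c(OC)c1 | intermediate (not isolated)
11 | (4R)-4-benzyl-3-[2-(3,4,5-trimethoxyphenyl)acetyl]-1,3-oxazolidin-2-one | COc1cc(CC(=O)N2[C@H](Cc3ccccc3)COC2=O)cc(OC)c1OC | intermediate
12 | sodium (Z)-enolate of 11: sodium (Z)-1-[(4R)-4-benzyl-2-oxo-1,3-oxazolidin-3-yl]-2-(3,4,5-trimethoxyphenyl)ethen-1-olate | [Na]O/C(=C\c1cc(OC)c(OC)c(OC)c1)N1[C@H](Cc2ccccc2)COC1=O | intermediate (not isolated)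
13 | (4R)-4-benzyl-3-[(2R)-2-(3,4,5-trimethoxyphenyl)propanoyl]-1,3-oxazolidin-2-one | C[C@H](c1cc(OC)c(OC)c(OC)c1)C(=O)N1[C@H](Cc2ccccc2)COC1=O | intermediate
14 | (2R)-2-(3,4,5-trimethoxyphenyl)propan-1-ol | C[C@H](c1cc(OC)c(OC)c(OC)c1)CO | intermediate
15 | (2R)-2-(3,4,5-trimethoxyphenyl)propanal | C[C@H](c1cc(OC)c(OC)c(OC)c1)C=O | intermediate
16 | lithium 5,6-dimethoxy-2-(prop-2-en-1-yl)cyclohexa-1,5-dien-1-olate | [Li]OC1=C(CC=C)CCC(OC)=C1OC | intermediate (not isolated)
17 | (6R)-6-[(1S,2R)-1-hydroxy-2-(3,4,5-trimethoxyphenyl)propyl]-2,3-dimethoxy-6-(prop-2-en-1-yl)cyclohex-2-en-1-one | C=CC[C@]1(CCC(OC)=C(OC)C1=O)[C@@H](O)[C@H](C)c1cc(OC)c(OC)c(OC)c1 | intermediate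
18 | (1S,2R)-1-[(1R)-3,4-dimethoxy-2-oxo-1-(prop-2-en-1-yl)cyclohex-3-en-1-yl]-2-(3,4,5-trimethoxyphenyl)propyl methanesulfonate | C=CC[C@]1(CCC(OC)=C(OC)C1=O)[C@@H](OS(C)(=O)=O)[C@H](C)c1cc(OC)c(OC)c(OC)c1 | intermediate
19 | phenonium ion pair: trans-(1S,2S)-1-[(1R)-3,4-dimethoxy-2-oxo-1-(prop-2-en-1-yl)cyclohex-3-en-1-yl]-5,6,7-trimethoxy-2-methylspiro[2.5]octa-4,7-dien-6-ylium methanesulfonate | C=CC[C@]1(CCC(OC)=C(OC)C1=O)[C@H]3[C@H](C)C32C=C(OC)C(=[O+]C)C(OC)=C2.CS(=O)(=O)[O-] | intermediate (not isolated)
20 | methoxy-oxocarbenium ion pair: O-methylated 21 (methylated on the C6 oxygen, cation delocalised over C6, C7 and C7a) methanesulfonate | C=CC[C@@]12CCC(=[O+]C)C(OC)=C1O[C@H](C)[C@H]2c1cc(OC)c(OC)c(OC)c1.CS(=O)(=O)[O-] | intermediate (not isolated)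
21 | (2R,3S,3aR)-7-methoxy-2-methyl-3a-(prop-2-en-1-yl)-3-(3,4,5-trimethoxyphenyl)-3,3a,4,5-tetrahydro-1-benzofuran-6(2H)-one | C=CC[C@@]12CCC(=O)C(OC)=C1O[C@H](C)[C@H]2c1cc(OC)c(OC)c(OC)c1 | intermediate
22 | potassium (2R,3S,3aS)-7-methoxy-2-methyl-3a-(prop-2-en-1-yl)-3-(3,4,5-trimethoxyphenyl)-2,3,3a,4-tetrahydro-1-benzofuran-6-olate | C=CC[C@@]12CC=C(O[K])C(OC)=C1O[C@H](C)[C@H]2c1cc(OC)c(OC)c(OC)c1 | intermediate (not isolated)
23 | (2R,3S,3aS,5S)-5-hydroxy-7-methoxy-2-methyl-3a-(prop-2-en-1-yl)-3-(3,4,5-trimethoxyphenyl)-3,3a,4,5-tetrahydro-1-benzofuran-6(2H)-one | C=CC[C@@]12C[C@H](O)C(=O)C(OC)=C1O[C@H](C)[C@H]2c1cc(OC)c(OC)c(OC)c1 | intermediate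
24 | (2R,3S,3aS,5S)-5,7-dimethoxy-2-methyl-3a-(prop-2-en-1-yl)-3-(3,4,5-trimethoxyphenyl)-3,3a,4,5-tetrahydro-1-benzofuran-6(2H)-one | C=CC[C@@]12C[C@H](OC)C(=O)C(OC)=C1O[C@H](C)[C@H]2c1cc(OC)c(OC)c(OC)c1 | target

## Step count and risks

Total: 13 steps. Longest linear sequence: 9 steps (steps 1–4 and 9–13 from 1; equally steps 5–8 and 9–13 from 8).

**Step 11 (key step).**
- What may go wrong: ionisation of the neopentylic sulfonate without effective aryl bridging. The trimethoxyphenyl ring is a weaker neighbouring group than a 4-methoxyphenyl ring, because its central methoxy group is twisted and the outer two are meta to the ipso carbon. The result would be proton loss to styrene-type alkenes or shift of a C3a substituent. Capture by the carbonyl oxygen may also be reversible, and demethylation of ion 20 may be slow in a solvent that solvates mesylate strongly, so that hydrolytic ring opening occurs on work-up.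
- Fallback: ring closure is separated from the aryl shift. Starting from 18, solvolysis in acetone–water over CaCO3 at 50 °C lets water take the bridged ion at C2 or hydrolyse ion 20. This should give 21 together with the ring-opened, aryl-shifted alcohol (6R)-6-[(1S,2R)-2-hydroxy-1-(3,4,5-trimethoxyphenyl)propyl]-2,3-dimethoxy-6-(prop-2-en-1-yl)cyclohex-2-en-1-one F1. F1 is then closed onto the C7a carbonyl by acid-catalysed ketalisation and elimination (pyridinium p-toluenesulfonate, toluene, 80 °C) with loss of methanol, and the route is rejoined at 21.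

**Step 9 (aldol).**
- What may go wrong: incomplete facial selectivity, because the pseudo-axial allyl group of the tetrasubstituted enolate crowds the Felkin–Anh rotamer of the aldehyde. Proton transfer from the acidic α-aryl aldehyde to enolate 16 would cause racemisation, and the hindered lithium aldolate may undergo retro-aldol cleavage.
- Fallback: an open-transition-state Mukaiyama aldol replaces the closed chair. Starting from 7, LiN(i-Pr)2 and then Me3SiCl give the silyl dienol ether [5,6-dimethoxy-2-(prop-2-en-1-yl)cyclohexa-1,5-dien-1-yl]oxy(trimethyl)silane F2. F2 is added to 15 with BF3·OEt2 in CH2Cl2 at −78 °C. No basic enolate is present and Felkin–Anh addition is strongly favoured, though the C3a/C3 relation is then less secure. The route is rejoined at 17.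

**Step 12 (C5 hydroxylation).**
- What may go wrong: modest facial selectivity, since the directing allyl group is two atoms from C5, and addition of the enolate to the sulfonyl imine released by the oxidant.
- Fallback: thermodynamic instead of kinetic control at C5. Starting from 21, the hydroxylation mixture containing the epimer (2R,3S,3aS,5R)-5-hydroxy-7-methoxy-2-methyl-3a-(prop-2-en-1-yl)-3-(3,4,5-trimethoxyphenyl)-3,3a,4,5-tetrahydro-1-benzofuran-6(2H)-one F3 is methylated as in step 13 without separation. This gives 24 together with (2R,3S,3aS,5R)-5,7-dimethoxy-2-methyl-3a-(prop-2-en-1-yl)-3-(3,4,5-trimethoxyphenyl)-3,3a,4,5-tetrahydro-1-benzofuran-6(2H)-one F4. DBU in toluene/MeOH then epimerises F4 through the C5 enol to the isomer with the equatorial methoxy group trans to allyl, and the route is rejoined at 24.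

**Step 13 (O-methylation).**
- What may go wrong: slow etherification of the hindered α-ketol, leaving time for enediol tautomerism, oxidation of the ketol by Ag2O or epimerisation at C5.
- Fallback: direct α-methoxylation that bypasses 23. Starting from 21, LiN(i-Pr)2 and Me3SiCl give the silyl enol ether trimethyl{[(2R,3S,3aS)-7-methoxy-2-methyl-3a-(prop-2-en-1-yl)-3-(3,4,5-trimethoxyphenyl)-2,3,3a,4-tetrahydro-1-benzofuran-6-yl]oxy}silane F5. F5 is methoxylated at C5 with iodosylbenzene (PhIO) and BF3·OEt2 in MeOH at −40 °C, a known α-methoxylation of silyl enol ethers. Any C5 epimer is corrected by the base equilibration described for step 12, and the route is rejoined at 24.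

## Further compounds

F1 | step 11 | (6R)-6-[(1S,2R)-2-hydroxy-1-(3,4,5-trimethoxyphenyl)propyl]-2,3-dimethoxy-6-(prop-2-en-1-yl)cyclohex-2-en-1-one | C=CC[C@]1(CCC(OC)=C(OC)C1=O)[C@H](c1cc(OC)c(OC)c(OC)c1)[C@@H](C)O
F2 | step 9 | [5,6-dimethoxy-2-(prop-2-en-1-yl)cyclohexa-1,5-dien-1-yl]oxy(trimethyl)silane | C=CCC1=C(O[Si](C)(C)C)C(OC)=C(OC)CC1
F3 | step 12 | (2R,3S,3aS,5R)-5-hydroxy-7-methoxy-2-methyl-3a-(prop-2-en-1-yl)-3-(3,4,5-trimethoxyphenyl)-3,3a,4,5-tetrahydro-1-benzofuran-6(2H)-one | C=CC[C@@]12C[C@@H](O)C(=O)C(OC)=C1O[C@H](C)[C@H]2c1cc(OC)c(OC)c(OC)c1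
F4 | step 12 | (2R,3S,3aS,5R)-5,7-dimethoxy-2-methyl-3a-(prop-2-en-1-yl)-3-(3,4,5-trimethoxyphenyl)-3,3a,4,5-tetrahydro-1-benzofuran-6(2H)-one | C=CC[C@@]12C[C@@H](OC)C(=O)C(OC)=C1O[C@H](C)[C@H]2c1cc(OC)c(OC)c(OC)c1
F5 | step 13 | trimethyl{[(2R,3S,3aS)-7-methoxy-2-methyl-3a-(prop-2-en-1-yl)-3-(3,4,5-trimethoxyphenyl)-2,3,3a,4-tetrahydro-1-benzofuran-6-yl]oxy}silane | C=CC[C@@]12CC=C(O[Si](C)(C)C)C(OC)=C1O[C@H](C)[C@H]2c1cc(OC)c(OC)c(OC)c1
A1 | alternative 1 | (4R,5R)-5-methyl-3-(prop-2-en-1-yl)-4-(3,4,5-trimethoxyphenyl)oxolan-2-one (C3 epimers, centre planarised in the key step) | C=CCC1C(=O)O[C@H](C)[C@H]1c1cc(OC)c(OC)c(OC)c1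
A2 | alternative 1 | 1,3-dimethoxybut-3-en-2-one | C=C(OC)C(=O)COC
A3 | alternative 1 | (4S,6S)-3-hydroxy-4-[(1S,2R)-2-hydroxy-1-(3,4,5-trimethoxyphenyl)propyl]-2,6-dimethoxy-4-(prop-2-en-1-yl)cyclohex-2-en-1-one | C=CC[C@]1(C[C@H](OC)C(=O)C(OC)=C1O)[C@H](c1cc(OC)c(OC)c(OC)c1)[C@@H](C)O
A4 | alternative 2 | dimethyl squarate (3,4-dimethoxycyclobut-3-ene-1,2-dione) | COC1=C(OC)C(=O)C1=O
A5 | alternative 2 | 4-{2-[(1R,2R)-2-(tert-butyldimethylsilyloxy)-1-(3,4,5-trimethoxyphenyl)propyl]penta-1,4-dien-1-yl}-4-hydroxy-2,3-dimethoxycyclobut-2-en-1-one (carbinol centre and alkene geometry not specified) | O=C1C(OC)=C(OC)C1(O)C=C(CC=C)[C@H](c1cc(OC)c(OC)c(OC)c1)[C@@H](C)O[Si](C)(C)C(C)(C)C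
A6 | alternative 2 | (6S)-6-[(1S,2R)-2-(tert-butyldimethylsilyloxy)-1-(3,4,5-trimethoxyphenyl)propyl]-2,3-dimethoxy-6-(prop-2-en-1-yl)cyclohex-2-ene-1,4-dione | C=CC[C@]1(CC(=O)C(OC)=C(OC)C1=O)[C@H](c1cc(OC)c(OC)c(OC)c1)[C@@H](C)O[Si](C)(C)C(C)(C)C
A7 | alternative 3 | (2Z)-2-methoxy-2-[(3S,4S,5R)-5-methyl-3-(2-oxoethyl)-3-(prop-2-en-1-yl)-4-(3,4,5-trimethoxyphenyl)oxolan-2-ylidene]acetaldehyde | C=CC[C@@]1(CC=O)/C(O[C@H](C)[C@H]1c1cc(OC)c(OC)c(OC)c1)=C(OC)\C=O
A8 | alternative 3 | (2R,3S,3aS,5S)-5-hydroxy-7-methoxy-2-methyl-3a-(prop-2-en-1-yl)-3-(3,4,5-trimethoxyphenyl)-3,3a,4,5-tetrahydro-1-benzofuran-6(2H)-one (identical with 23) | C=CC[C@@]12C[C@H](O)C(=O)C(OC)=C1O[C@H](C)[C@H]2c1cc(OC)c(OC)c(OC)c1
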